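Compare the amber run with Saturday's first: both hold 0.050 M of starting complex, and they differ in the charge of incoming ligand and in time.

in all of them: starting complex 0.050 M
- amber: incoming ligand 0.58 equiv; run made earlier
- Tuesday's: incoming ligand 1.30 equiv; time 10 min
- Saturday's: incoming ligand 1.00 equiv; time 10 min

amber run (percent of the starting complex charged)

| time / min | complex with three exchanged / % | complex with two exchanged / % | starting complex / % | complex with one exchanged / % |
|---|---|---|---|---|
| 0.417 | 0 | 0.5 | 91.4 | 7.8 |
| 1.33 | 0.5 | 2.6 | 82.7 | 14.8 |
| 2.50 | 0.4 | 4.7 | 77.2 | 16.9 |
| 4.00 | 0.6 | 5.7 | 74.3 | 18.6 |
| 5.00 | 0.7 | 5.6 | 74.0 | 19.2 |

(readings scatter by 0.3 percentage points)

- the numbers in the tables scatter by 0.3 percentage points (one standard deviation)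
- steps that have been proposed: complex with two exchanged + incoming ligand -> leaving ligand + complex with three exchanged; incoming ligand <-> dormant form; starting complex + incoming ligand -> leaving ligand + complex with one exchanged; complex with one exchanged + incoming ligand -> leaving ligand + complex with two exchanged; complex with three exchanged <-> isomer of the product; complex with three exchanged + incoming ligand -> leaving ligand + complex with four exchanged
- no earlier run changes the charge of incoming ligand; that part of a forecast is a guess
- a reading of complex with three exchanged is of its free form alone

1. which of these there is most of at the end, counted by the starting complex in it, Tuesday's (complex with two exchanged / starting complex / complex with three exchanged / complex with one exchanged)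
2. which of these there is most of at the end, counted by the starting complex in it, Saturday's (complex with two exchanged / starting complex / complex with three exchanged / complex with one exchanged)
3. final amount of the leader among these, as a percentage of the starting complex charged, in Tuesday's
4. final amount of the leader among these, as a percentage of the starting complex charged, in Saturday's

I gave the extra time little weight. Between 4.00 min and 5.00 min the amber run lost 0.3 percentage points of starting complex, which is about the scatter, far less than the 8.6 points lost by 0.417 min. Yet 74.0% of starting complex still stood there, so I treated incoming ligand as the limiting reagent. The read exchanges account for 56.0% of its charge, and I put the rest down to the dormant form.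

The loss of starting complex carries c(incoming ligand) as a factor, and so does each forward step removing incoming ligand. Divide one rate by the other and time drops out, provided any return from the dormant form is left aside; I left it aside, as an assumption. I therefore carried one quantity. The reach, 0.519 /equiv in the amber run, is the natural logarithm of charged over remaining starting complex, per equivalent of incoming ligand charged. Holding c(starting complex) fixed, I guessed that the reach survives a change of charge. That gave me 50.9% for Tuesday's and 59.5% for Saturday's. Each is more than the remainder, so starting complex should lead.

The forecast named starting complex for Tuesday's at 52% (45% to 58%) and starting complex for Saturday's at 60% (54% to 65%), “assuming the dormancy scales with charge”. My figures stood slightly lower.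

Tuesday's ended with starting complex leading at 49.7%, Saturday's with starting complex leading at 57.7%.

    complex with two exchanged + incoming ligand → leaving ligand + complex with three exchanged (k = 17.0 /M/min)
    incoming ligand ⇌ dormant form (K = 5.90, k = 0.360 /min)
    starting complex + incoming ligand → leaving ligand + complex with one exchanged (k = 8.20 /M/min)
    complex with one exchanged + incoming ligand → leaving ligand + complex with two exchanged (k = 17.0 /M/min)
    complex with three exchanged ⇌ isomer of the product (K = 0.390, k = 0.370 /min)
    complex with three exchanged + incoming ligand → leaving ligand + complex with four exchanged (k = 27.0 /M/min)

Saturday's own reach came to 0.550 /equiv, against the amber run's 0.519 /equiv, and its starting complex was still falling, from 60.5% at 5.00 min to 57.7% at 10.0 min. I then put the amber reach on the neighbour of Saturday's charged with 4.00 equiv of incoming ligand, which gave 12.5% of starting complex. That flask ended with 12.2% of starting complex, and its largest share stood as complex with four exchanged, at 49.0%.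

The numbers in the tables were generated by integration from invented constants; scatter was added.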